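**Retrosynthetic overview**

1. Rhoiptelol B ⇐ hydrogenolysis of three O‑benzyl groups, preceded by equatorial hydride delivery (L‑Selectride) to a 2,6‑cis‑tetrahydropyran‑4‑one, which sets the axial C4–OH.
2. The pyranone ⇐ C2–C3 bond: mediated anodic oxidation of a 4‑(benzyloxy)‑3‑methoxybenzyl ether to an aryl oxocarbenium ion, trapped by a tethered enol acetate (sets C2 cis to C6).
3. Enol acetate ⇐ Ru‑catalysed AcOH addition to a homopropargylic ether ⇐ Williamson etherification of a syn homopropargylic alcohol.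
4. Homopropargylic alcohol ⇐ chelation‑controlled propargylation (sets C6) of an α‑benzyloxy aldehyde ⇐ O‑benzyl‑L‑tyrosine by diazotisation with retention (C1′).
5. Ring order: both arenes are purchased; the tetrahydropyran is the only ring formed (step 7).

Assumption: O‑benzyl‑L‑tyrosine, allenyltributylstannane and 4‑(benzyloxy)‑3‑methoxybenzyl chloride are treated as catalogue items; if the chloride is unavailable it is one step (SOCl2) from the commercial alcohol.

Target stereochemistry planned for: (2R,4S,6S)‑2‑(4‑hydroxy‑3‑methoxyphenyl)‑6‑[(1S)‑1‑hydroxy‑2‑(4‑hydroxyphenyl)ethyl]oxan‑4‑ol. The 2,6‑substituents are cis (both equatorial), the 4‑OH is axial (trans to both), and the C6–O/C1′–OH pair is syn.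

---

**Step 1**
Reactants: 1, O‑benzyl‑L‑tyrosine
Product: 2, (S)‑3‑[4‑(benzyloxy)phenyl]‑2‑hydroxypropanoic acid
Conditions: NaNO2, 1 M H2SO4, 1,4‑dioxane/H2O, 0 °C → rt
Reagents that add atoms: water, O
Why: Diazotisation of an α‑amino acid; the carboxylate displaces N2 to an α‑lactone that water reopens, so two inversions give net retention and C1′ (S) comes directly from tyrosine.

**Step 2**
Reactants: 2
Product: 3, benzyl (S)‑2‑(benzyloxy)‑3‑[4‑(benzyloxy)phenyl]propanoate
Conditions: BnBr (3 equiv), Ag2O (2.5 equiv), TBAI (cat.), CH2Cl2, rt, dark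
Reagents that add atoms: benzyl bromide, BrCc1ccccc1
Why: Silver(I) oxide‑mediated O‑benzylation esterifies the acid and etherifies the α‑hydroxyl without strong base, so the α‑centre is not epimerised; the α‑OBn is the chelating group needed in step 4.

**Step 3**
Reactants: 3
Product: 4, (S)‑2‑(benzyloxy)‑3‑[4‑(benzyloxy)phenyl]propanal
Conditions: DIBAL‑H (1.1 equiv), CH2Cl2, −78 °C; MeOH, Rochelle salt; short silica plug, used at once
Reagents that add atoms: none
Why: Partial ester reduction; the α‑alkoxy group chelates aluminium and holds the tetrahedral intermediate at −78 °C until quench, and immediate use avoids α‑epimerisation.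

**Step 4**
Reactants: 4; 5, allenyltributylstannane
Product: 6, (2S,3S)‑2‑(benzyloxy)‑1‑[4‑(benzyloxy)phenyl]hex‑5‑yn‑3‑ol
Conditions: MgBr2·OEt2 (2 equiv), CH2Cl2, −78 → −20 °C
Reagents that add atoms: allenyltributylstannane (5), C=C=C[Sn](CCCC)(CCCC)CCCC (supplies the propargyl C3 unit)
Why: Chelation‑controlled (Cram‑chelate) SE2′ propargylation; Mg bridges C=O and the α‑OBn and the stannane attacks the face opposite the CH2Ar group, giving the syn (2S,3S) alcohol and so setting C6 from C1′.

**Step 5**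
Reactants: 6; 7, 4‑(benzyloxy)‑3‑methoxybenzyl chloride
Product: 8, 1‑(benzyloxy)‑4‑({[(2S,3S)‑2‑(benzyloxy)‑1‑[4‑(benzyloxy)phenyl]hex‑5‑yn‑3‑yl]oxy}methyl)‑2‑methoxybenzene
Conditions: NaH (1.2 equiv), TBAI (cat.), THF/DMF, 0 °C → rt
Reagents that add atoms: 4‑(benzyloxy)‑3‑methoxybenzyl chloride (7), COc1cc(CCl)ccc1OCc1ccccc1
Why: Williamson etherification; the alkoxide forms selectively over the acetylide (pKa about 17 vs 25) and no stereocentre is touched.

**Step 6**
Reactants: 8
Product: 9, (4S,5S)‑5‑(benzyloxy)‑4‑{[4‑(benzyloxy)‑3‑methoxybenzyl]oxy}‑6‑[4‑(benzyloxy)phenyl]hex‑1‑en‑2‑yl acetate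
Conditions: [RuCl2(p‑cymene)]2 (2 mol%), P(2‑furyl)3 (4 mol%), Na2CO3 (cat.), AcOH (2 equiv), toluene, 80 °C
Reagents that add atoms: acetic acid, CC(=O)O
Why: Ru‑catalysed Markovnikov addition of a carboxylic acid to a terminal alkyne gives the 2‑acetoxy‑1‑alkene; the buffered medium leaves the electron‑rich benzylic ether intact.

**Step 7 (key ring‑forming step)**
Reactants: 9
Product: 10, (2R,6S)‑2‑[4‑(benzyloxy)‑3‑methoxyphenyl]‑6‑{(1S)‑1‑(benzyloxy)‑2‑[4‑(benzyloxy)phenyl]ethyl}oxan‑4‑one
Conditions: undivided cell, RVC(+)/Pt(−), constant current, 2.2 F/mol; (4‑BrC6H4)3N (20 mol%), 2,6‑lutidine (3 equiv), nBu4NPF6 (0.1 M), MeCN/CH2Cl2 4:1, 4 Å MS, rt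
Reagents that add atoms: none
Why: Proposed new method: mediated anodic C–H oxidation/cyclisation. The anodically generated triarylaminium radical cation (about +1.05 V vs SCE) oxidises the most electron‑rich arene, the 3,4‑dialkoxybenzyl ether; the 4‑benzyloxyphenyl ring, the plain benzyl ethers and the enol acetate are harder to oxidise. Lutidine removes the benzylic proton of the radical cation and a second electron transfer gives the (E)‑aryl oxocarbenium ion. The enol acetate captures it through a chair transition state with the C6 side chain equatorial, forming C2–C3 and setting C2 cis to C6 (2R). Acetyl is lost to lutidine and H2 forms at the cathode. The closest known reactions are the stoichiometric DDQ‑mediated oxidative C–H cyclisation of benzylic ethers onto enol acetates and the triarylamine‑mediated anodic cleavage of p‑methoxybenzyl ethers; intramolecular C–C trapping of an anodically generated acyclic benzylic oxocarbenium ion has not been demonstrated.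

**Step 8**
Reactants: 10
Product: 11, (2R,4S,6S)‑2‑[4‑(benzyloxy)‑3‑methoxyphenyl]‑6‑{(1S)‑1‑(benzyloxy)‑2‑[4‑(benzyloxy)phenyl]ethyl}oxan‑4‑ol
Conditions: L‑Selectride, THF, −78 °C; NaOH/H2O2 work‑up
Reagents that add atoms: none
Why: Substrate‑controlled ketone reduction; the bulky hydride attacks the 2,6‑diequatorial chair from the equatorial direction, giving the axial alcohol trans to both substituents (4S).

**Step 9**
Reactants: 11
Product: 12, rhoiptelol B
Conditions: H2 (1 atm), 10% Pd/C, EtOAc, rt; stop when O‑debenzylation is complete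
Reagents that add atoms: none
Why: Hydrogenolysis removes the two aryl benzyl ethers and the secondary benzyl ether; the hindered ring C2–O bond is cleaved much more slowly in EtOAc, and no stereocentre is affected.

---

**Compound list**

1 | O‑benzyl‑L‑tyrosine | N[C@@H](Cc1ccc(OCc2ccccc2)cc1)C(=O)O | starting material
2 | (S)‑3‑[4‑(benzyloxy)phenyl]‑2‑hydroxypropanoic acid | O=C(O)[C@@H](O)Cc1ccc(OCc2ccccc2)cc1 | intermediate
3 | benzyl (S)‑2‑(benzyloxy)‑3‑[4‑(benzyloxy)phenyl]propanoate | O=C(OCc1ccccc1)[C@@H](OCc1ccccc1)Cc1ccc(OCc2ccccc2)cc1 | intermediate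
4 | (S)‑2‑(benzyloxy)‑3‑[4‑(benzyloxy)phenyl]propanal | O=C[C@@H](OCc1ccccc1)Cc1ccc(OCc2ccccc2)cc1 | intermediate
5 | allenyltributylstannane | C=C=C[Sn](CCCC)(CCCC)CCCC | starting material
6 | (2S,3S)‑2‑(benzyloxy)‑1‑[4‑(benzyloxy)phenyl]hex‑5‑yn‑3‑ol | C#CC[C@H](O)[C@@H](OCc1ccccc1)Cc1ccc(OCc2ccccc2)cc1 | intermediate
7 | 4‑(benzyloxy)‑3‑methoxybenzyl chloride | COc1cc(CCl)ccc1OCc1ccccc1 | starting material
8 | 4‑(benzyloxy)‑3‑methoxybenzyl ether of 6 | C#CC[C@H](OCc1ccc(OCc2ccccc2)c(OC)c1)[C@@H](OCc1ccccc1)Cc1ccc(OCc2ccccc2)cc1 | intermediate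
9 | (4S,5S)‑5‑(benzyloxy)‑4‑{[4‑(benzyloxy)‑3‑methoxybenzyl]oxy}‑6‑[4‑(benzyloxy)phenyl]hex‑1‑en‑2‑yl acetate | C=C(OC(C)=O)C[C@H](OCc1ccc(OCc2ccccc2)c(OC)c1)[C@@H](OCc1ccccc1)Cc1ccc(OCc2ccccc2)cc1 | intermediate
10 | (2R,6S)‑2‑[4‑(benzyloxy)‑3‑methoxyphenyl]‑6‑{(1S)‑1‑(benzyloxy)‑2‑[4‑(benzyloxy)phenyl]ethyl}oxan‑4‑one | COc1cc([C@H]2CC(=O)C[C@@H]([C@@H](OCc3ccccc3)Cc3ccc(OCc4ccccc4)cc3)O2)ccc1OCc1ccccc1 | intermediate
11 | (2R,4S,6S)‑2‑[4‑(benzyloxy)‑3‑methoxyphenyl]‑6‑{(1S)‑1‑(benzyloxy)‑2‑[4‑(benzyloxy)phenyl]ethyl}oxan‑4‑ol | COc1cc([C@H]2C[C@H](O)C[C@@H]([C@@H](OCc3ccccc3)Cc3ccc(OCc4ccccc4)cc3)O2)ccc1OCc1ccccc1 | intermediate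
12 | rhoiptelol B | COc1cc([C@H]2C[C@H](O)C[C@@H]([C@@H](O)Cc3ccc(O)cc3)O2)ccc1O | target

---

**Totals**

Total steps: 9. Longest linear sequence: 9 (from O‑benzyl‑L‑tyrosine).

**Steps most likely to fail**

1. Step 7 (proposed anodic cyclisation). Risks are competing oxidation of the 4‑benzyloxyphenyl ring or of product 10, capture of the oxocarbenium ion by the neighbouring C1′‑OBn oxygen, and hydrolysis by adventitious water. Fallback (known chemistry): from aldehyde 4, a chelation‑controlled Mukaiyama aldol (MgBr2·OEt2) with the TMS enol ether of (E)‑4‑[4‑(benzyloxy)‑3‑methoxyphenyl]but‑3‑en‑2‑one, then acid‑catalysed 6‑endo oxa‑Michael cyclisation under thermodynamic control, gives the same 2,6‑cis ketone 10 and rejoins at step 8.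

2. Step 4 (chelation‑controlled propargylation). Risks are erosion of the syn:anti ratio and epimerisation of aldehyde 4. Fallback: take both carbinol centres from L‑tartaric acid via (2S,2′S)‑2,2′‑bioxirane. Mono‑opening with 4‑BnOC6H4MgBr/CuI, O‑benzylation of the resulting alcohol, and opening of the second epoxide with lithium acetylide gives 6 without any induced stereocentre.

3. Step 9 (global hydrogenolysis). The risk is competitive cleavage of the ring C2–O benzylic bond next to the electron‑rich arene. Fallback: rebuild the series with non‑hydrogenolytic protection, with both phenols as TBS ethers and the C1′ oxygen as a MOM ether (still chelating in step 4), and unmask at the end with TBAF followed by mild acid.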